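Ring B, the central 2,4-disubstituted furan, is cut at C2–C3 and at the C2–CH2 bridge bond. C2 is a ketone-level carbon between two methylenes and becomes C2 of a 1,3-dithiane. C3 and C4 are the carbons of a 2,2-disubstituted epoxide whose oxygen is later expelled, while C5 and O1 are its silyloxymethyl arm. In one flask the lithiated silyl dithiane opens the pentynyl epoxide, a 1,4-Brook shift regenerates the carbanion, and 3-(bromomethyl)furan (ring A) alkylates it. Hydrolysis and acid then aromatise ring B; the methylalkyne, an Evans-derived (R)-alkene and a methyl tetronate complete the chain.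

Key step: step 5

Assumption: 4-hydroxy-3-methylfuran-2(5H)-one (3-methyltetronic acid) is taken as a purchasable building block; the epoxide and the compounds that carry its quaternary carbon are racemic, which is immaterial because that centre is erased when ring B aromatises.

Step 1
Reactants: 1 5-bromopent-2-yne; 2 prop-2-yn-1-ol
Product: 5 2-methylidenehept-5-yn-1-ol, via pent-3-yn-1-ylmagnesium bromide 3 (not isolated), via cyclic alkenylmagnesium alkoxide 4 (not isolated)
Conditions: 1 (2.5 equiv), Mg, THF, rt; then 2, CuI (10 mol %), Et2O/THF, −10 °C → rt; sat. aq NH4Cl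
Reagents that add atoms: magnesium, [Mg] (held only in intermediates 3 and 4)
Why: Copper-catalysed anti-carbomagnesiation of the propargylic magnesium alkoxide should deliver the alkyl group to the internal alkyne carbon and give chelate 4, which is protonated to the 2-substituted allyl alcohol; the internal alkyne of the chain has no directing alkoxide and should stay inert.

Step 2
Reactants: 5 2-methylidenehept-5-yn-1-ol
Product: 6 tert-butyldimethyl[(2-methylidenehept-5-yn-1-yl)oxy]silane
Conditions: TBSCl, imidazole, CH2Cl2, 0 °C → rt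
Reagents that add atoms: tert-butyldimethylsilyl chloride, CC(C)(C)[Si](C)(C)Cl
Why: Routine silylation of a primary allylic alcohol masks the oxygen that will become O1 of ring B, using the same silyl group that later migrates so that any oxygen-to-oxygen silyl exchange is degenerate.

Step 3
Reactants: 6 tert-butyldimethyl[(2-methylidenehept-5-yn-1-yl)oxy]silane
Product: 7 tert-butyldimethyl{[2-(pent-3-yn-1-yl)oxiran-2-yl]methoxy}silane (racemic)
Conditions: mCPBA, NaHCO3, CH2Cl2, 0 °C → rt
Reagents that add atoms: 3-chloroperoxybenzoic acid, OOC(=O)c1cccc(Cl)c1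
Why: Prilezhaev epoxidation should take the electron-rich 1,1-disubstituted alkene much faster than the internal alkyne, with bicarbonate protecting the tertiary epoxide and the silyl ether; the new stereocentre forms racemic and is erased in step 7.

Step 4
Reactants: 8 furan-3-ylmethanol
Product: 9 3-(bromomethyl)furan
Conditions: PBr3 (0.4 equiv), pyridine (cat.), Et2O, −10 → 0 °C; dried ether solution used at once
Reagents that add atoms: phosphorus tribromide, BrP(Br)Br
Why: SN2 bromination of a primary furylmethyl alcohol through its phosphite ester is standard; the labile bromide is kept cold and used immediately.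

Step 5
Reactants: 10 2-(tert-butyldimethylsilyl)-1,3-dithiane; 7 tert-butyldimethyl{[2-(pent-3-yn-1-yl)oxiran-2-yl]methoxy}silane; 9 3-(bromomethyl)furan
Product: 14 2-{2,3-bis[(tert-butyldimethylsilyl)oxy]-2-(pent-3-yn-1-yl)propyl}-2-(furan-3-ylmethyl)-1,3-dithiane (racemic), via 2-lithio-2-(tert-butyldimethylsilyl)-1,3-dithiane 11 (not isolated), via lithium alkoxide of the epoxide-opened silyl dithiane 12 (not isolated), via O-silylated 2-lithiodithiane 13 (not isolated)
Conditions: t-BuLi, Et2O, −78 → −45 °C; 7, Et2O, −78 → 0 °C; then HMPA/THF, −78 → −40 °C; then 9, −78 → −20 °C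
Reagents that add atoms: tert-butyllithium, [Li]C(C)(C)C (lithium held only in intermediates 11 to 13)
Why: tert-Butyllithium deprotonates the silyl dithiane, and in ether anion 11 attacks the unsubstituted epoxide CH2 by SN2 (the C2–C3 bond of ring B) to give tertiary alkoxide 12, which keeps silicon on carbon while no polar cosolvent is present. HMPA then triggers the 1,4-Brook shift through a five-membered cyclic transition state, moving silicon to the tertiary oxygen and regenerating a dithiane-stabilised carbanion 13 at the same carbon, which is alkylated by SN2 with the furylmethyl bromide (the C2–CH2 bridge bond). The closest known reaction type is the solvent-controlled three-component coupling of a 2-silyl-1,3-dithiane with an epoxide and an alkyl halide; because the epoxide here is 2,2-disubstituted, silyl transfer onto a tertiary alkoxide is the demanding element and is given time before the bromide is added. No ring is closed and no stereocentre is created, the carbinol centre being inherited racemic from 7. The step needs opening at CH2 only, which the fully substituted other epoxide carbon secures, and one epoxide plus one bromide per dithiane, which withholding HMPA until the epoxide is consumed secures; the methyl-capped alkyne offers no acidic proton to quench the anions.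

Step 6
Reactants: 14 2-{2,3-bis[(tert-butyldimethylsilyl)oxy]-2-(pent-3-yn-1-yl)propyl}-2-(furan-3-ylmethyl)-1,3-dithiane
Product: 15 4-[(tert-butyldimethylsilyl)oxy]-4-{[(tert-butyldimethylsilyl)oxy]methyl}-1-(furan-3-yl)non-7-yn-2-one (racemic)
Conditions: MeI, CaCO3, MeCN/H2O (9:1), 45 °C
Reagents that add atoms: water, O
Why: Alkylative dithiane hydrolysis (S-methylation, then attack of water under carbonate buffering) should unveil the ketone without oxidants or heavy-metal salts that would endanger the furan, the alkyne or the silyl ethers.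

Step 7
Reactants: 15 4-[(tert-butyldimethylsilyl)oxy]-4-{[(tert-butyldimethylsilyl)oxy]methyl}-1-(furan-3-yl)non-7-yn-2-one
Product: 17 2-(furan-3-ylmethyl)-4-(pent-3-yn-1-yl)furan, via cyclic hemiketal 16 (not isolated)
Conditions: p-TsOH·H2O (0.2 equiv), THF/H2O (20:1), rt → 45 °C
Reagents that add atoms: none
Why: Acid should cleave the primary silyl ether, the freed hydroxyl closes onto the ketone (5-exo-trig) to hemiketal 16, and loss of water followed by expulsion of the tertiary allylic silyloxy group aromatises ring B (acid cyclodehydration of a γ-hydroxy-β-oxy ketone), so the 2,4-pattern follows from connectivity.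

Step 8
Reactants: 17 2-(furan-3-ylmethyl)-4-(pent-3-yn-1-yl)furan
Product: 19 2-(furan-3-ylmethyl)-4-[(3E)-4-iodopent-3-en-1-yl]furan, via alkenylzirconocene chloride 18 (not isolated)
Conditions: Cp2Zr(H)Cl (2.5 equiv), THF, 50 °C; then I2, THF, −78 → 0 °C
Reagents that add atoms: iodine, [I][I]; chloridohydridozirconocene, [H][Zr](Cl)(C1C=CC=C1)C1C=CC=C1 (zirconium held only in intermediate 18)
Why: syn-Hydrozirconation of the internal alkyne with excess hydride under equilibrating conditions should place zirconium on the less hindered, methyl-bearing carbon, and iodinolysis with retention then gives the (E)-2-iodoalkene, the geometry being fixed by the syn addition.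

Step 9
Reactants: 20 (4S)-4-benzyl-3-propanoyl-1,3-oxazolidin-2-one; 21 3-iodoprop-1-ene (allyl iodide)
Product: 23 (4S)-4-benzyl-3-[(2R)-2-methylpent-4-enoyl]-1,3-oxazolidin-2-one, via sodium Z-enolate 22 (not isolated)
Conditions: NaN(SiMe3)2, THF, −78 °C; then 21, −78 → −45 °C
Reagents that add atoms: sodium bis(trimethylsilyl)amide, [Na]N([Si](C)(C)C)[Si](C)(C)C (sodium held only in intermediate 22)
Why: Evans asymmetric alkylation: the chelated (Z)-enolate is allylated on the face opposite the benzyl group of the (S)-auxiliary, which sets the (R) methyl-bearing stereocentre of the target.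

Step 10
Reactants: 23 (4S)-4-benzyl-3-[(2R)-2-methylpent-4-enoyl]-1,3-oxazolidin-2-one
Product: 24 (2R)-2-methylpent-4-en-1-ol
Conditions: LiBH4, MeOH (1 equiv), Et2O, 0 °C
Reagents that add atoms: none
Why: Reductive cleavage of the N-acyloxazolidinone with borohydride gives the primary alcohol without touching the α-stereocentre and returns the auxiliary.

Step 11
Reactants: 24 (2R)-2-methylpent-4-en-1-ol
Product: 25 tert-butyldimethyl{[(2R)-2-methylpent-4-en-1-yl]oxy}silane
Conditions: TBSCl, imidazole, CH2Cl2, rt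
Reagents that add atoms: tert-butyldimethylsilyl chloride, CC(C)(C)[Si](C)(C)Cl
Why: Routine silylation makes the volatile alcohol easy to handle and keeps the oxygen inert through hydroboration and cross-coupling.

Step 12
Reactants: 25 tert-butyldimethyl{[(2R)-2-methylpent-4-en-1-yl]oxy}silane; 19 2-(furan-3-ylmethyl)-4-[(3E)-4-iodopent-3-en-1-yl]furan
Product: 27 tert-butyl({(2R,6E)-9-[5-(furan-3-ylmethyl)furan-3-yl]-2,6-dimethylnon-6-en-1-yl}oxy)dimethylsilane, via B-alkyl-9-BBN 26 (not isolated)
Conditions: 9-BBN, THF, 0 °C → rt; then aq Cs2CO3, 19, Pd(dppf)Cl2·CH2Cl2 (5 mol %), AsPh3, DMF, rt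
Reagents that add atoms: 9-borabicyclo[3.3.1]nonane, [H]B1C2CCCC1CCC2 (boron held only in intermediate 26)
Why: Anti-Markovnikov hydroboration of the terminal alkene followed by B-alkyl Suzuki–Miyaura coupling with the alkenyl iodide should join the fragments with retention of the (E) geometry and leave the remote stereocentre untouched.

Step 13
Reactants: 27 tert-butyl({(2R,6E)-9-[5-(furan-3-ylmethyl)furan-3-yl]-2,6-dimethylnon-6-en-1-yl}oxy)dimethylsilane
Product: 28 (2R,6E)-9-[5-(furan-3-ylmethyl)furan-3-yl]-2,6-dimethylnon-6-en-1-ol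
Conditions: TBAF, THF, 0 °C → rt
Reagents that add atoms: none
Why: Fluoride-mediated desilylation of a primary silyl ether is routine and leaves furans and alkene alone.

Step 14
Reactants: 28 (2R,6E)-9-[5-(furan-3-ylmethyl)furan-3-yl]-2,6-dimethylnon-6-en-1-ol
Product: 29 (2R,6E)-9-[5-(furan-3-ylmethyl)furan-3-yl]-2,6-dimethylnon-6-enal
Conditions: Dess–Martin periodinane, NaHCO3, CH2Cl2, 0 °C → rt; used directly
Reagents that add atoms: none
Why: Dess–Martin oxidation under buffered, non-basic conditions should give the α-methyl aldehyde without epimerisation.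

Step 15
Reactants: 30 4-hydroxy-3-methylfuran-2(5H)-one
Product: 31 4-methoxy-3-methylfuran-2(5H)-one
Conditions: Me2SO4, K2CO3, acetone, reflux
Reagents that add atoms: dimethyl sulfate, COS(=O)(=O)OC
Why: O-Methylation of the vinylogous acid with a hard methylating agent gives the methyl tetronate, which blocks the acidic hydroxyl and directs later deprotonation to C5.

Step 16
Reactants: 31 4-methoxy-3-methylfuran-2(5H)-one; 29 (2R,6E)-9-[5-(furan-3-ylmethyl)furan-3-yl]-2,6-dimethylnon-6-enal
Product: 33 5-{(2R,6E)-9-[5-(furan-3-ylmethyl)furan-3-yl]-1-hydroxy-2,6-dimethylnon-6-en-1-yl}-4-methoxy-3-methylfuran-2(5H)-one (mixture at the two new centres), via lithiated methyl tetronate 32 (not isolated)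
Conditions: LiN(iPr)2 (commercial solution), THF, −78 °C; then 29, −78 °C; AcOH quench at −78 °C
Reagents that add atoms: lithium diisopropylamide, [Li]N(C(C)C)C(C)C (lithium held only in intermediate 32)
Why: Deprotonation at C5 gives an aromatic 2-oxidofuran anion that should add to the aldehyde at low temperature faster than it enolises it (aldol addition); the two new stereocentres form unselectively and are both erased in step 17.

Step 17
Reactants: 33 5-{(2R,6E)-9-[5-(furan-3-ylmethyl)furan-3-yl]-1-hydroxy-2,6-dimethylnon-6-en-1-yl}-4-methoxy-3-methylfuran-2(5H)-one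
Product: 35 (5Z)-5-{(2R,6E)-9-[5-(furan-3-ylmethyl)furan-3-yl]-2,6-dimethylnon-6-en-1-ylidene}-4-methoxy-3-methylfuran-2(5H)-one, via mesylate 34 (not isolated)
Conditions: MsCl, Et3N, CH2Cl2, 0 °C; then DBU, 0 °C → rt
Reagents that add atoms: methanesulfonyl chloride, CS(=O)(=O)Cl (held only in intermediate 34)
Why: Mesylation and E1cB elimination through the acidic C5 position should give the alkylidene butenolide, with (Z) favoured because the (E) isomer would press the branched chain against the 4-methoxy group; the methyl-bearing stereocentre carries no acidic hydrogen under these conditions.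

Step 18
Reactants: 35 (5Z)-5-{(2R,6E)-9-[5-(furan-3-ylmethyl)furan-3-yl]-2,6-dimethylnon-6-en-1-ylidene}-4-methoxy-3-methylfuran-2(5H)-one
Product: 36 (5Z)-5-{(2R,6E)-9-[5-(furan-3-ylmethyl)furan-3-yl]-2,6-dimethylnon-6-en-1-ylidene}-4-hydroxy-3-methylfuran-2(5H)-one (CID54702820)
Conditions: LiSPr (from n-PrSH and n-BuLi), HMPA, rt; then 1 M HCl
Reagents that add atoms: none
Why: SN2 O-demethylation of the vinylogous methyl ester by a soft thiolate in a dipolar aprotic solvent should release the tetronate, and acidification gives the tetronic acid with furans, alkenes and the stereocentre unchanged.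

Compound list
1 | 5-bromopent-2-yne | CC#CCCBr | starting material
2 | prop-2-yn-1-ol (propargyl alcohol) | C#CCO | starting material
3 | pent-3-yn-1-ylmagnesium bromide | CC#CCC[Mg]Br | intermediate
4 | cyclic alkenylmagnesium alkoxide, 4-(pent-3-yn-1-yl)-2,5-dihydro-1,2-oxamagnesole | CC#CCCC1=C[Mg]OC1 | intermediate
5 | 2-methylidenehept-5-yn-1-ol | CC#CCCC(=C)CO | intermediate
6 | tert-butyldimethyl[(2-methylidenehept-5-yn-1-yl)oxy]silane | CC#CCCC(=C)CO[Si](C)(C)C(C)(C)C | intermediate
7 | tert-butyldimethyl{[2-(pent-3-yn-1-yl)oxiran-2-yl]methoxy}silane (racemic) | CC#CCCC1(CO[Si](C)(C)C(C)(C)C)CO1 | intermediate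
8 | furan-3-ylmethanol | OCc1ccoc1 | starting material
9 | 3-(bromomethyl)furan | BrCc1ccoc1 | intermediate
10 | 2-(tert-butyldimethylsilyl)-1,3-dithiane | CC(C)(C)[Si](C)(C)C1SCCCS1 | starting material
11 | 2-lithio-2-(tert-butyldimethylsilyl)-1,3-dithiane | [Li]C1([Si](C)(C)C(C)(C)C)SCCCS1 | intermediate
12 | lithium 1-[(tert-butyldimethylsilyl)oxy]-2-{[2-(tert-butyldimethylsilyl)-1,3-dithian-2-yl]methyl}hept-5-yn-2-olate (racemic) | CC#CCCC(CO[Si](C)(C)C(C)(C)C)(O[Li])CC1([Si](C)(C)C(C)(C)C)SCCCS1 | intermediate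
13 | 2-{2,3-bis[(tert-butyldimethylsilyl)oxy]-2-(pent-3-yn-1-yl)propyl}-2-lithio-1,3-dithiane (racemic) | CC#CCCC(CO[Si](C)(C)C(C)(C)C)(O[Si](C)(C)C(C)(C)C)CC1([Li])SCCCS1 | intermediate
14 | 2-{2,3-bis[(tert-butyldimethylsilyl)oxy]-2-(pent-3-yn-1-yl)propyl}-2-(furan-3-ylmethyl)-1,3-dithiane (racemic) | CC#CCCC(CO[Si](C)(C)C(C)(C)C)(O[Si](C)(C)C(C)(C)C)CC1(Cc2ccoc2)SCCCS1 | intermediate
15 | 4-[(tert-butyldimethylsilyl)oxy]-4-{[(tert-butyldimethylsilyl)oxy]methyl}-1-(furan-3-yl)non-7-yn-2-one (racemic) | CC#CCCC(CO[Si](C)(C)C(C)(C)C)(O[Si](C)(C)C(C)(C)C)CC(=O)Cc1ccoc1 | intermediate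
16 | 4-[(tert-butyldimethylsilyl)oxy]-2-(furan-3-ylmethyl)-4-(pent-3-yn-1-yl)oxolan-2-ol (cyclic hemiketal, stereoisomer mixture) | CC#CCCC1(O[Si](C)(C)C(C)(C)C)COC(O)(Cc2ccoc2)C1 | intermediate
17 | 2-(furan-3-ylmethyl)-4-(pent-3-yn-1-yl)furan | CC#CCCc1coc(Cc2ccoc2)c1 | intermediate
18 | chlorido{(2E)-5-[5-(furan-3-ylmethyl)furan-3-yl]pent-2-en-2-yl}zirconocene | C/C(=C\CCc1coc(Cc2ccoc2)c1)[Zr](Cl)(C1C=CC=C1)C1C=CC=C1 | intermediate
19 | 2-(furan-3-ylmethyl)-4-[(3E)-4-iodopent-3-en-1-yl]furan | I/C(C)=C/CCc1coc(Cc2ccoc2)c1 | intermediate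
20 | (4S)-4-benzyl-3-propanoyl-1,3-oxazolidin-2-one | CCC(=O)N1[C@@H](Cc2ccccc2)COC1=O | starting material
21 | 3-iodoprop-1-ene (allyl iodide) | C=CCI | starting material
22 | sodium (Z)-enolate of 20 | C/C=C(\O[Na])N1[C@@H](Cc2ccccc2)COC1=O | intermediate
23 | (4S)-4-benzyl-3-[(2R)-2-methylpent-4-enoyl]-1,3-oxazolidin-2-one | C=CC[C@@H](C)C(=O)N1[C@@H](Cc2ccccc2)COC1=O | intermediate
24 | (2R)-2-methylpent-4-en-1-ol | C=CC[C@@H](C)CO | intermediate
25 | tert-butyldimethyl{[(2R)-2-methylpent-4-en-1-yl]oxy}silane | C=CC[C@@H](C)CO[Si](C)(C)C(C)(C)C | intermediate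
26 | 9-{(4R)-5-[(tert-butyldimethylsilyl)oxy]-4-methylpentyl}-9-borabicyclo[3.3.1]nonane | CC(C)(C)[Si](C)(C)OC[C@H](C)CCCB1C2CCCC1CCC2 | intermediate
27 | tert-butyl({(2R,6E)-9-[5-(furan-3-ylmethyl)furan-3-yl]-2,6-dimethylnon-6-en-1-yl}oxy)dimethylsilane | CC(C)(C)[Si](C)(C)OC[C@H](C)CCC/C(C)=C/CCc1coc(Cc2ccoc2)c1 | intermediate
28 | (2R,6E)-9-[5-(furan-3-ylmethyl)furan-3-yl]-2,6-dimethylnon-6-en-1-ol | OC[C@H](C)CCC/C(C)=C/CCc1coc(Cc2ccoc2)c1 | intermediate
29 | (2R,6E)-9-[5-(furan-3-ylmethyl)furan-3-yl]-2,6-dimethylnon-6-enal | O=C[C@H](C)CCC/C(C)=C/CCc1coc(Cc2ccoc2)c1 | intermediate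
30 | 4-hydroxy-3-methylfuran-2(5H)-one (3-methyltetronic acid) | CC1=C(O)COC1=O | starting material
31 | 4-methoxy-3-methylfuran-2(5H)-one | COC1=C(C)C(=O)OC1 | intermediate
32 | lithium 4-methoxy-3-methylfuran-2-olate (C5-lithiated methyl tetronate) | [Li]Oc1occ(OC)c1C | intermediate
33 | 5-{(2R,6E)-9-[5-(furan-3-ylmethyl)furan-3-yl]-1-hydroxy-2,6-dimethylnon-6-en-1-yl}-4-methoxy-3-methylfuran-2(5H)-one (mixture at C5 and the carbinol carbon) | CC1=C(OC)C(C(O)[C@H](C)CCC/C(C)=C/CCc2coc(Cc3ccoc3)c2)OC1=O | intermediate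
34 | methanesulfonate of 33 | CC1=C(OC)C(C(OS(C)(=O)=O)[C@H](C)CCC/C(C)=C/CCc2coc(Cc3ccoc3)c2)OC1=O | intermediate
35 | (5Z)-5-{(2R,6E)-9-[5-(furan-3-ylmethyl)furan-3-yl]-2,6-dimethylnon-6-en-1-ylidene}-4-methoxy-3-methylfuran-2(5H)-one | CC1=C(OC)/C(=C/[C@H](C)CCC/C(C)=C/CCc2coc(Cc3ccoc3)c2)OC1=O | intermediate
36 | (5Z)-5-{(2R,6E)-9-[5-(furan-3-ylmethyl)furan-3-yl]-2,6-dimethylnon-6-en-1-ylidene}-4-hydroxy-3-methylfuran-2(5H)-one | CC1=C(O)/C(=C/[C@H](C)CCC/C(C)=C/CCc2coc(Cc3ccoc3)c2)OC1=O | target

Total steps: 18. Longest linear sequence: 13 steps (1, 2, 3, 5, 6, 7, 8, 12, 13, 14, 16, 17, 18).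

Steps most likely to fail

Step 5. Attack of the bulky silyl dithiane anion on the neopentyl-like epoxide CH2 may be slow, and silyl transfer onto the tertiary alkoxide may lag, so that protonated or O-alkylated material is carried through instead of the doubly alkylated dithiane. The fallback sets out from 7 and rejoins the route at 13, and hence 14, making the same two bonds in separate classical dithiane alkylations. 1,3-Dithiane is deprotonated (n-BuLi, THF, −30 °C) to 2-lithio-1,3-dithiane F1, the least hindered acyl anion equivalent, which opens 7 at CH2 to give the tertiary alcohol 1-[(tert-butyldimethylsilyl)oxy]-2-(1,3-dithian-2-ylmethyl)hept-5-yn-2-ol F2. TBSOTf and 2,6-lutidine silylate the tertiary hydroxyl to give 2-{2,3-bis[(tert-butyldimethylsilyl)oxy]-2-(pent-3-yn-1-yl)propyl}-1,3-dithiane F3. Deprotonation of F3 (t-BuLi, THF/HMPA, −78 °C) generates carbanion 13 directly, which 9 alkylates to 14.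

Step 8. Migration of zirconium to the methyl-bearing carbon may stay incomplete, giving a regioisomeric iodoalkene that is hard to remove, and iodine may attack the electron-rich furans. The fallback sets out from 17 and rejoins the route at 27, fixing regiochemistry and geometry by a stereoselective double cross-coupling of a 1,1-dibromoalkene instead of a hydrometalation. Semi-hydrogenation of 17 (H2, Pd/CaCO3 poisoned with Pb(OAc)2, quinoline) gives 2-(furan-3-ylmethyl)-4-[(3Z)-pent-3-en-1-yl]furan F4. Dihydroxylation (OsO4 cat., NMO) gives 5-[5-(furan-3-ylmethyl)furan-3-yl]pentane-2,3-diol F5, and NaIO4 cleavage gives 3-[5-(furan-3-ylmethyl)furan-3-yl]propanal F6. Ramirez olefination (CBr4, PPh3) gives 4-(4,4-dibromobut-3-en-1-yl)-2-(furan-3-ylmethyl)furan F7. B-alkyl Suzuki–Miyaura coupling of borane 26 (Pd(dppf)Cl2, Cs2CO3) takes place at the less hindered bromine, trans to the chain, and gives tert-butyl({(2R,6Z)-6-bromo-9-[5-(furan-3-ylmethyl)furan-3-yl]-2-methylnon-6-en-1-yl}oxy)dimethylsilane F8. Methylation of F8 with retention (Me2Zn, Pd(t-Bu3P)2, THF) gives 27.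

Step 18. The thiolate may add to the alkylidene butenolide or displace the oxygen substituent at C4 instead of attacking the methyl group, and the basic medium may erode the allylic stereocentre. The fallback sets out from 29 and 30 and rejoins the route at 36, carrying the tetronic acid oxygen as an acetal that mild acid removes. MOMCl and i-Pr2NEt convert 30 into 4-(methoxymethoxy)-3-methylfuran-2(5H)-one F9, and LiN(iPr)2 (THF, −78 °C) gives its C5 lithium derivative, lithium 4-(methoxymethoxy)-3-methylfuran-2-olate F10. Addition to 29 gives the aldol adduct 5-{(2R,6E)-9-[5-(furan-3-ylmethyl)furan-3-yl]-1-hydroxy-2,6-dimethylnon-6-en-1-yl}-4-(methoxymethoxy)-3-methylfuran-2(5H)-one F11. MsCl and Et3N give its methanesulfonate F12, and DBU eliminates it to (5Z)-5-{(2R,6E)-9-[5-(furan-3-ylmethyl)furan-3-yl]-2,6-dimethylnon-6-en-1-ylidene}-4-(methoxymethoxy)-3-methylfuran-2(5H)-one F13. Dilute HCl in THF at room temperature cleaves the acetal of F13 to give 36.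

Further compounds
F1 | step 5 | 2-lithio-1,3-dithiane | [Li]C1SCCCS1
F2 | step 5 | 1-[(tert-butyldimethylsilyl)oxy]-2-(1,3-dithian-2-ylmethyl)hept-5-yn-2-ol | CC#CCCC(O)(CO[Si](C)(C)C(C)(C)C)CC1SCCCS1
F3 | step 5 | 2-{2,3-bis[(tert-butyldimethylsilyl)oxy]-2-(pent-3-yn-1-yl)propyl}-1,3-dithiane | CC#CCCC(CO[Si](C)(C)C(C)(C)C)(O[Si](C)(C)C(C)(C)C)CC1SCCCS1
F4 | step 8 | 2-(furan-3-ylmethyl)-4-[(3Z)-pent-3-en-1-yl]furan | C/C=C\CCc1coc(Cc2ccoc2)c1
F5 | step 8 | 5-[5-(furan-3-ylmethyl)furan-3-yl]pentane-2,3-diol | CC(O)C(O)CCc1coc(Cc2ccoc2)c1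
F6 | step 8 | 3-[5-(furan-3-ylmethyl)furan-3-yl]propanal | O=CCCc1coc(Cc2ccoc2)c1
F7 | step 8 | 4-(4,4-dibromobut-3-en-1-yl)-2-(furan-3-ylmethyl)furan | BrC(Br)=CCCc1coc(Cc2ccoc2)c1
F8 | step 8 | tert-butyl({(2R,6Z)-6-bromo-9-[5-(furan-3-ylmethyl)furan-3-yl]-2-methylnon-6-en-1-yl}oxy)dimethylsilane | CC(C)(C)[Si](C)(C)OC[C@H](C)CCC/C(Br)=C/CCc1coc(Cc2ccoc2)c1
F9 | step 18 | 4-(methoxymethoxy)-3-methylfuran-2(5H)-one | COCOC1=C(C)C(=O)OC1
F10 | step 18 | lithium 4-(methoxymethoxy)-3-methylfuran-2-olate | [Li]Oc1occ(OCOC)c1C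
F11 | step 18 | 5-{(2R,6E)-9-[5-(furan-3-ylmethyl)furan-3-yl]-1-hydroxy-2,6-dimethylnon-6-en-1-yl}-4-(methoxymethoxy)-3-methylfuran-2(5H)-one | CC1=C(OCOC)C(C(O)[C@H](C)CCC/C(C)=C/CCc2coc(Cc3ccoc3)c2)OC1=O
F12 | step 18 | methanesulfonate of F11 | CC1=C(OCOC)C(C(OS(C)(=O)=O)[C@H](C)CCC/C(C)=C/CCc2coc(Cc3ccoc3)c2)OC1=O
F13 | step 18 | (5Z)-5-{(2R,6E)-9-[5-(furan-3-ylmethyl)furan-3-yl]-2,6-dimethylnon-6-en-1-ylidene}-4-(methoxymethoxy)-3-methylfuran-2(5H)-one | CC1=C(OCOC)/C(=C/[C@H](C)CCC/C(C)=C/CCc2coc(Cc3ccoc3)c2)OC1=O
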